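The C3–C4–C5 array of the cyclohexane ring is a latent aldol: C5–OH lies β to C3, and C4 carries its own oxygen. With C3 imagined as a ketone, C2–C3–C4 is a hydroxyacetone unit and C4–C5 an aldol bond; everything rests on that disconnection. An L-proline-catalysed 6-enolendo aldol cyclisation (Hajos–Parrish type) of an acyclic keto-aldehyde closes the carbocycle at C4–C5 and sets both carbinol centres in one operation. The precursor holds only the C1 quaternary centre, built by self-regeneration of stereocentres on a pivalaldehyde dioxolanone of an L-allylglycine-derived hydroxy acid; ozonolysis of its two alkene arms unmasks the carbonyls. Directed reduction, lactone–acetonide formation, O1-caffeoylation and acid hydrolysis complete the route.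

Key step: step 7

Remarks: locants C1–C6 in the text are those of quinic acid (C1 quaternary; C3–OH and C4–OH cis; C5–OH cis to the carboxyl). 3,4-Di-O-acetylcaffeic acid (16) is treated as a purchasable compound.

Step 1
Reactants: 1 2-methylenepropane-1,3-diol
Product: 2 2-[(triethylsilyloxy)methyl]prop-2-en-1-ol
Conditions: NaH (1.0 equiv), THF, 0 °C → rt; then Et3SiCl (1.0 equiv), 0 °C → rt
Reagents that add atoms: chlorotriethylsilane CC[Si](Cl)(CC)CC
Why: One equivalent of NaH converts the symmetric diol into a sparingly soluble monoalkoxide that is silylated once (O-silylation, statistical desymmetrisation of a diol), and no stereocentre is formed.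

Step 2
Reactants: 2 2-[(triethylsilyloxy)methyl]prop-2-en-1-ol
Product: 4 [2-(bromomethyl)prop-2-en-1-yl]oxy(triethyl)silane, via allylic mesylate 3 (not isolated)
Conditions: MsCl, Et3N, THF, −20 °C; then LiBr, 0 °C → rt
Reagents that add atoms: lithium bromide [Li+].[Br-]; methanesulfonyl chloride CS(=O)(=O)Cl (its atoms stay in intermediate 3 only)
Why: Mesylation followed by Finkelstein-type SN2 displacement with bromide at the unhindered allylic carbon should give the allylic bromide without touching the silyl ether, and no stereocentre is involved.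

Step 3
Reactants: 5 L-allylglycine
Product: 6 (S)-2-hydroxypent-4-enoic acid
Conditions: NaNO2, 1 M H2SO4 (aq), 0 °C → rt
Reagents that add atoms: water O
Why: Diazotisation of the α-amino acid proceeds with overall retention because the neighbouring carboxylate first closes an α-lactone that water then opens (double inversion), so the S centre of 5 is carried into 6.

Step 4
Reactants: 6 (S)-2-hydroxypent-4-enoic acid
Product: 7 (2S,5S)-2-tert-butyl-5-(prop-2-en-1-yl)-1,3-dioxolan-4-one
Conditions: t-BuCHO, TsOH·H2O (cat.), H2SO4 (cat.), pentane, reflux, water separator; chromatography to remove the minor trans acetal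
Reagents that add atoms: pivalaldehyde CC(C)(C)C=O
Why: Acid-catalysed acetalisation with azeotropic removal of water gives the 1,3-dioxolan-4-one, whose new acetal centre (S) is set cis to the allyl group under thermodynamic control, which stores the chirality of C1 for the self-regeneration-of-stereocentres tactic.

Step 5
Reactants: 7 (2S,5S)-2-tert-butyl-5-(prop-2-en-1-yl)-1,3-dioxolan-4-one; 4 [2-(bromomethyl)prop-2-en-1-yl]oxy(triethyl)silane
Product: 9 (2S,5R)-2-tert-butyl-5-(prop-2-en-1-yl)-5-{2-[(triethylsilyloxy)methyl]prop-2-en-1-yl}-1,3-dioxolan-4-one, via lithium enolate 8 (not isolated)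
Conditions: LiN(iPr)2, THF, −78 °C; then 4, −78 → −30 °C
Reagents that add atoms: lithium diisopropylamide [Li+].CC(C)[N-]C(C)C (lithium is held in intermediate 8 only)
Why: Deprotonation erases the C5 centre but the acetal centre persists, and the planar enolate is alkylated (SN2 enolate alkylation) on the face anti to the tert-butyl group, so the new arm takes the place of the former hydrogen and the quaternary carbon (quinate C1) is formed with R configuration.

Step 6
Reactants: 9 (2S,5R)-2-tert-butyl-5-(prop-2-en-1-yl)-5-{2-[(triethylsilyloxy)methyl]prop-2-en-1-yl}-1,3-dioxolan-4-one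
Product: 11 (2S,5R)-2-tert-butyl-5-(2-oxoethyl)-5-[2-oxo-3-(triethylsilyloxy)propyl]-1,3-dioxolan-4-one, via bis-ozonide 10 (not isolated)
Conditions: O3, CH2Cl2, −78 °C; then Me2S, −78 °C → rt; chromatography
Reagents that add atoms: ozone [O-][O+]=O
Why: Ozonolysis with reductive work-up cleaves the terminal alkene to the C5 aldehyde and the 1,1-disubstituted alkene to the C3 ketone without touching the acetal, the silyl ether or the quaternary centre, and chromatography frees the keto-aldehyde from formaldehyde before the aldol step.

Step 7
Reactants: 11 (2S,5R)-2-tert-butyl-5-(2-oxoethyl)-5-[2-oxo-3-(triethylsilyloxy)propyl]-1,3-dioxolan-4-one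
Product: 13 (2S,5R,8S,9R)-2-tert-butyl-9-hydroxy-8-(triethylsilyloxy)-1,3-dioxaspiro[4.5]decane-4,7-dione, via proline enamine 12 (not isolated)
Conditions: L-proline (30 mol %), DMSO, rt
Reagents that add atoms: L-proline OC(=O)[C@@H]1CCCN1 (catalyst; its atoms are in intermediate 12 only)
Why: L-Proline condenses with the C3 ketone to the (E)-enamine 12 on the silyloxy-bearing side, C4 of this enamine adds to the C5 aldehyde while the proline carboxylic acid hydrogen-bonds the aldehyde oxygen, and hydrolysis of the iminium returns the catalyst; the closest known reaction type is the proline-catalysed Hajos–Parrish (Eder–Sauer–Wiechert) 6-enolendo aldolisation, here with an α-oxygenated ketone donor as in proline aldols of hydroxyacetone. The cyclohexane ring is closed in the 6-(enolendo)-exo-trig mode by forming the C4–C5 bond. C5 (R) is set by the catalyst: in the chair-like transition state the aldehyde oxygen must point to the carboxylic acid and the C6 tether must stay gauche to C3, which exposes the aldehyde face that places the new hydroxyl cis to the C1 carbonyl, the same sense as in the Hajos–Parrish ketol formed with L-proline. C4 (S) follows from the (E)-enamine geometry (OSiEt3 trans to nitrogen, which avoids allylic strain with the pyrrolidine ring) and from attack on the enamine face syn to the carboxylic acid, so both new C–O bonds are axial in the transition-state chair and become the trans-diequatorial 4,5-dioxygen pattern after ring flip. The step needs regioselectivity (enamine towards C4 and not C2, secured because attack from C2 or from the aldehyde enamine could only close a four-membered ring), chemoselectivity for addition over dehydration or loss of the C1 acetal oxygen (weakly acidic, base-free medium at room temperature), and diastereoselection relative to C1, which rests on catalyst control with the planar dioxolanone carbonyl, and not the acetal oxygen, lying 1,3-diaxial to the developing alkoxide.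

Step 8
Reactants: 13 (2S,5R,8S,9R)-2-tert-butyl-9-hydroxy-8-(triethylsilyloxy)-1,3-dioxaspiro[4.5]decane-4,7-dione
Product: 14 (2S)-2-tert-butyl-7,9-dihydroxy-8-(triethylsilyloxy)-1,3-dioxaspiro[4.5]decan-4-one (7-OH and 8-OSiEt3 cis to ring oxygen O1; 9-OH cis to the ring carbonyl)
Conditions: Me4NBH(OAc)3, MeCN/AcOH (1:1), −30 → −20 °C; aq. KNaC4H4O6 work-up
Reagents that add atoms: none
Why: In this hydroxyl-directed reduction (Evans–Saksena type) the acetoxyborohydride exchanges onto the free C5 hydroxyl and delivers hydride intramolecularly to the C3 carbonyl, which should give the 1,3-anti diol with C3–OH (R) trans to C5–OH and cis to the C4 and C1 oxygens, the C1 oxygen being tied up in the acetal so that it cannot direct.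

Step 9
Reactants: 14 (2S)-2-tert-butyl-7,9-dihydroxy-8-(triethylsilyloxy)-1,3-dioxaspiro[4.5]decan-4-one
Product: 15 3,4-O-isopropylidene-1,5-quinide (1,5-lactone 3,4-acetonide of quinic acid; free tertiary 1-OH)
Conditions: TsOH·H2O (20 mol %), acetone/2,2-dimethoxypropane (3:1), 50 °C
Reagents that add atoms: 2,2-dimethoxypropane COC(C)(C)OC
Why: Three acid-catalysed events should converge on the thermodynamically favoured tricycle, namely cleavage of the triethylsilyl ether by the methanol present, ketalisation of the cis-3,4-diol (acetonide formation), and attack of the C5 hydroxyl on the cis-disposed dioxolanone carbonyl with loss of pivalaldehyde (transesterification to the γ-lactone), which leaves the tertiary C1 hydroxyl as the only free OH and changes no stereocentre.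

Step 10
Reactants: 15 3,4-O-isopropylidene-1,5-quinide; 16 (E)-3,4-diacetoxycinnamic acid
Product: 18 1-O-[(E)-3,4-diacetoxycinnamoyl]-3,4-O-isopropylidene-1,5-quinide, via acid chloride 17 (not isolated)
Conditions: 16, (COCl)2, DMF (cat.), CH2Cl2, 0 °C → rt, evaporate; then 15, pyridine, DMAP, CH2Cl2, rt
Reagents that add atoms: oxalyl chloride ClC(=O)C(=O)Cl (chlorine is held in intermediate 17 only)
Why: The acid chloride acylates the hindered tertiary C1 hydroxyl, the only free hydroxyl of 15, under nucleophilic catalysis by DMAP (acyl transfer from an acid chloride), and no stereocentre is touched.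

Step 11
Reactants: 18 1-O-[(E)-3,4-diacetoxycinnamoyl]-3,4-O-isopropylidene-1,5-quinide
Product: 19 1-O-caffeoylquinic acid
Conditions: 1 M HCl (aq)/THF, rt
Reagents that add atoms: water O
Why: Aqueous acid hydrolyses the acetonide, the two phenolic acetates and the strained bicyclic lactone, while the hindered tertiary cinnamate ester should survive because ester migration and cleavage at O1 are base-promoted processes that are avoided here, and no stereocentre is touched.

Compound list
1 | 2-methylenepropane-1,3-diol | OCC(=C)CO | starting material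
2 | 2-[(triethylsilyloxy)methyl]prop-2-en-1-ol | OCC(=C)CO[Si](CC)(CC)CC | intermediate
3 | 2-[(triethylsilyloxy)methyl]prop-2-en-1-yl methanesulfonate | CS(=O)(=O)OCC(=C)CO[Si](CC)(CC)CC | intermediate (not isolated)
4 | [2-(bromomethyl)prop-2-en-1-yl]oxy(triethyl)silane | BrCC(=C)CO[Si](CC)(CC)CC | intermediate
5 | L-allylglycine, (S)-2-aminopent-4-enoic acid | C=CC[C@H](N)C(=O)O | starting material
6 | (S)-2-hydroxypent-4-enoic acid | C=CC[C@H](O)C(=O)O | intermediate
7 | (2S,5S)-2-tert-butyl-5-(prop-2-en-1-yl)-1,3-dioxolan-4-one (cis) | C=CC[C@@H]1O[C@H](C(C)(C)C)OC1=O | intermediate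
8 | lithium enolate of 7 (acetal carbon S) | C=CCC1=C(O[Li])O[C@@H](C(C)(C)C)O1 | intermediate (not isolated)
9 | (2S,5R)-2-tert-butyl-5-(prop-2-en-1-yl)-5-{2-[(triethylsilyloxy)methyl]prop-2-en-1-yl}-1,3-dioxolan-4-one (new arm trans to tert-butyl) | C=CC[C@]1(CC(=C)CO[Si](CC)(CC)CC)O[C@H](C(C)(C)C)OC1=O | intermediate
10 | bis-ozonide of 9 (two 1,2,4-trioxolanes, mixture at the trioxolane carbons) | C1(OCOO1)C[C@]2(CC3(CO[Si](CC)(CC)CC)OCOO3)O[C@H](C(C)(C)C)OC2=O | intermediate (not isolated)
11 | (2S,5R)-2-tert-butyl-5-(2-oxoethyl)-5-[2-oxo-3-(triethylsilyloxy)propyl]-1,3-dioxolan-4-one | O=CC[C@]1(CC(=O)CO[Si](CC)(CC)CC)O[C@H](C(C)(C)C)OC1=O | intermediate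
12 | (E)-enamine of the C3 ketone of 11 with L-proline (C3=C4, OSiEt3 trans to N) | O=CC[C@]1(C/C(N2CCC[C@H]2C(=O)O)=C\O[Si](CC)(CC)CC)O[C@H](C(C)(C)C)OC1=O | intermediate (not isolated)
13 | (2S,5R,8S,9R)-2-tert-butyl-9-hydroxy-8-(triethylsilyloxy)-1,3-dioxaspiro[4.5]decane-4,7-dione | CC(C)(C)[C@H]2O[C@]1(C(=O)O2)C[C@@H](O)[C@H](O[Si](CC)(CC)CC)C(=O)C1 | intermediate
14 | (2S)-2-tert-butyl-7,9-dihydroxy-8-(triethylsilyloxy)-1,3-dioxaspiro[4.5]decan-4-one, quinic acid configuration on the carbocycle | CC(C)(C)[C@H]2O[C@]1(C(=O)O2)C[C@@H](O)[C@H](O[Si](CC)(CC)CC)[C@H](O)C1 | intermediate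
15 | 3,4-O-isopropylidene-1,5-quinide | O[C@]1(C(=O)O3)C[C@@H]3[C@@H]2OC(C)(C)O[C@@H]2C1 | intermediate
16 | (E)-3,4-diacetoxycinnamic acid (3,4-di-O-acetylcaffeic acid) | CC(=O)Oc1ccc(/C=C/C(=O)O)cc1OC(C)=O | starting material
17 | (E)-3,4-diacetoxycinnamoyl chloride | CC(=O)Oc1ccc(/C=C/C(=O)Cl)cc1OC(C)=O | intermediate (not isolated)
18 | 1-O-[(E)-3,4-diacetoxycinnamoyl]-3,4-O-isopropylidene-1,5-quinide | O=C(/C=C/c4ccc(OC(C)=O)c(OC(C)=O)c4)O[C@]1(C(=O)O3)C[C@@H]3[C@@H]2OC(C)(C)O[C@@H]2C1 | intermediate
19 | 1-O-caffeoylquinic acid | O=C(/C=C/c1ccc(O)c(O)c1)O[C@]1(C(=O)O)C[C@@H](O)[C@H](O)[C@H](O)C1 | target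

Total step count: 11. Longest linear sequence: 9 (steps 3 to 11, from L-allylglycine).

Steps most likely to fail

Step 7 (aldol ring closure). The process at risk is stereocontrol and chemoselectivity. The catalyst-preferred transition state may be destabilised by the C1 substituents (mismatched double stereodifferentiation). The aldehyde enamine may expel the C1 acetal oxygen by β-elimination. The ketol may dehydrate. The fallback sets out from 11 and makes the dehydration deliberate. Pyrrolidinium acetate (cat.) in toluene at 50 °C should give the aldol condensation product, the spiro 8-silyloxy-cyclohex-8-en-7-one F1, in which the ring closure still forms the same bond, now as C4=C5. 1,2-Reduction with NaBH4/CeCl3·7H2O in MeOH at −78 °C (Luche) should then give the allylic alcohol F2, hydride entering anti to the pseudo-axial C1 acetal oxygen. Hydroboration of the silyl enol ether with BH3·THF and oxidation with NaBO3·4H2O adds H to C4 and OH to C5 in syn fashion on the face opposite to the C3 oxygen. This returns to the route at 14.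

Step 8 (directed reduction). The process at risk is facial control of hydride delivery, for example after silyl migration from O4 to O5 or by competing non-directed reduction. The fallback sets out from 13 and replaces hydroxyl direction by steric approach control. Et3SiOSO2CF3/2,6-lutidine (CH2Cl2, −78 °C) gives the 4,5-bis(triethylsilyl) ether ketone F3. LiBH(s-Bu)3 in THF at −78 °C should attack equatorially, away from the axial C1 acetal oxygen, to give the axial C3 alcohol F4. F4 is submitted to the conditions of step 9, which cleave both silyl ethers, and the route is rejoined at 15.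

Step 9 (desilylation, acetonide formation and lactonisation in one pot). The process at risk is incomplete desilylation, or methanolysis of the dioxolanone to a methyl ester that lactonises sluggishly. The fallback sets out from 14 and separates deprotection from reprotection. 1 M HCl (aq)/THF at rt hydrolyses the silyl ether and the dioxolanone to free (−)-quinic acid F5. Acetone/2,2-dimethoxypropane/TsOH·H2O at reflux then converts the free acid into the lactone acetonide, and the route is rejoined at 15.

Further compounds
F1 | step 7 | (2S,5R)-2-tert-butyl-8-(triethylsilyloxy)-1,3-dioxaspiro[4.5]dec-8-ene-4,7-dione | CC(C)(C)[C@H]2O[C@]1(C(=O)O2)CC=C(O[Si](CC)(CC)CC)C(=O)C1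
F2 | step 7 | (2S)-2-tert-butyl-7-hydroxy-8-(triethylsilyloxy)-1,3-dioxaspiro[4.5]dec-8-en-4-one (7-OH cis to ring oxygen O1) | CC(C)(C)[C@H]2O[C@]1(C(=O)O2)CC=C(O[Si](CC)(CC)CC)[C@H](O)C1
F3 | step 8 | (2S,5R,8S,9R)-2-tert-butyl-8,9-bis(triethylsilyloxy)-1,3-dioxaspiro[4.5]decane-4,7-dione | CC(C)(C)[C@H]2O[C@]1(C(=O)O2)C[C@@H](O[Si](CC)(CC)CC)[C@H](O[Si](CC)(CC)CC)C(=O)C1
F4 | step 8 | (2S)-2-tert-butyl-7-hydroxy-8,9-bis(triethylsilyloxy)-1,3-dioxaspiro[4.5]decan-4-one, quinic acid configuration on the carbocycle | CC(C)(C)[C@H]2O[C@]1(C(=O)O2)C[C@@H](O[Si](CC)(CC)CC)[C@H](O[Si](CC)(CC)CC)[C@H](O)C1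
F5 | step 9 | (−)-quinic acid | O[C@]1(C(=O)O)C[C@@H](O)[C@H](O)[C@H](O)C1
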